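**Plan**
- Retrosynthesis: the 15-membered ansa ring is cut at its Z-CH=CH (ring-closing metathesis). The azepinone is then cut at the vinyl-CH–C(=O) bond and the N–C(quinone ring) bond, and the quaternary carbon is cut from the quinone ring (Michael addition to a quinone ester).
- Enabling feature: the lactam C(=O)–NH sits between a carbon of ring A (quinone ring) and the vinyl CH, ortho to the ring-A carbon that bears the quaternary centre. An aryl carboxyl at that position first activates the quinone for the Michael step; after a Curtius 1,2-shift of the ring carbon from C to N it is the isocyanate carbon, which the CH3 of an acetyl group on the quaternary carbon attacks.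
- Forward order: benzene ring B, then ring A (Stobbe annulation), aryl ketone side chain, quinone ester, quaternary centre, azepinedione ring C, enamide, 15-membered ring, quinone, deprotection.
- Stereochemistry: the ethyl-bearing centre comes from an oxazolidinone-directed conjugate addition; the two oxygenated centres from an alkoxyallylboration; the quaternary centre from a cinchona-catalysed Michael addition; the Z-alkene from Z-selective metathesis; the lactam alkene is cis by ring size.

Key step: step 17

Remark (assumption): the sense of induction in steps 13 and 15 is taken from the accepted models for diisopinocampheyl allylboranes and for cinchona-catalysed quinone arylation.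

**Step 1**
Reactants: 1 4-methoxy-3-methylbenzaldehyde; 2 diallyl succinate
Product: 3 (3E)-3-[(allyloxy)carbonyl]-4-(4-methoxy-3-methylphenyl)but-3-enoic acid
Conditions: NaH, allyl alcohol (cat.), THF, 0 → 23 °C; then 1 M HCl
Reagents that add atoms: none
Why: Stobbe condensation (enolate addition, lactonisation, E1cB ring opening) should give the E half-ester, in which the aryl group is cis to CH2CO2H as the next ring closure requires.

**Step 2**
Reactants: 3 Stobbe half-ester
Product: 4 allyl 4-acetoxy-6-methoxy-7-methylnaphthalene-2-carboxylate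
Conditions: Ac2O, NaOAc, 120 °C
Reagents that add atoms: acetic anhydride, CC(=O)OC(C)=O
Why: The mixed anhydride should acylate the ring intramolecularly (Friedel–Crafts type) at the ortho carbon para to CH3 and flanked only by H, the other ortho carbon being hindered by CH3, and the naphthol formed is acetylated in situ.

**Step 3**
Reactants: 4 naphthyl acetate
Product: 5 allyl 4-acetoxy-5-formyl-6-methoxy-7-methylnaphthalene-2-carboxylate
Conditions: Cl2CHOMe, TiCl4, CH2Cl2, −20 → 0 °C; then H2O
Reagents that add atoms: dichloromethyl methyl ether, COC(Cl)Cl; water, O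
Why: Rieche formylation should take place on ring B (ring A is deactivated by ester and acetate) at its α-position ortho to OMe, the most nucleophilic site of a 2-methoxynaphthalene.

**Step 4**
Reactants: 5 formyl naphthyl acetate
Product: 6 allyl 5-formyl-4-hydroxy-6-methoxy-7-methylnaphthalene-2-carboxylate
Conditions: K2CO3 (cat.), allyl alcohol, 0 → 23 °C
Reagents that add atoms: none
Why: Base-catalysed transesterification should cleave only the activated aryl acetate, and allyl alcohol as solvent leaves the allyl ester unchanged.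

**Step 5**
Reactants: 7 (4S)-4-benzyl-1,3-oxazolidin-2-one; 8 (2E)-pent-2-enoic acid
Product: 10 (4S)-4-benzyl-3-[(2E)-pent-2-enoyl]-1,3-oxazolidin-2-one, via mixed pivalic anhydride 9 (not isolated)
Conditions: t-BuCOCl, Et3N, THF, −20 °C; then LiCl, 7, 23 °C
Reagents that add atoms: none
Why: N-Acylation of the oxazolidinone through the mixed anhydride is routine and attacks the less hindered carbonyl.

**Step 6**
Reactants: 10 N-pentenoyl oxazolidinone
Product: 11 (4S)-4-benzyl-3-[(3R)-3-ethylpent-4-enoyl]-1,3-oxazolidin-2-one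
Conditions: CH2=CHMgBr, CuBr·SMe2, THF, −78 → −20 °C; aq. NH4Cl
Reagents that add atoms: vinylmagnesium bromide, C=C[Mg]Br
Why: Copper-mediated conjugate addition to the magnesium-chelated s-cis enoyl imide should occur on the face opposite the benzyl group and so set the (3R) centre.

**Step 7**
Reactants: 11 conjugate adduct
Product: 12 (3R)-3-ethylpent-4-en-1-ol
Conditions: LiBH4, H2O (1 equiv), Et2O, 0 °C
Reagents that add atoms: none
Why: Reductive cleavage of the imide releases the primary alcohol and the auxiliary, and the β-stereocentre cannot epimerise.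

**Step 8**
Reactants: 12 homoallylic-branched alcohol
Product: 13 (3R)-5-bromo-3-ethylpent-1-ene
Conditions: CBr4, PPh3, CH2Cl2, 0 °C
Reagents that add atoms: carbon tetrabromide, BrC(Br)(Br)Br
Why: The Appel reaction substitutes the primary carbon by SN2 and leaves the stereocentre untouched.

**Step 9**
Reactants: 13 bromide; 6 peri-hydroxy aldehyde
Product: 15 allyl 5-[(4R)-4-ethyl-1-hydroxyhex-5-en-1-yl]-4-hydroxy-6-methoxy-7-methylnaphthalene-2-carboxylate (both carbinol epimers), via Grignard reagent 14 (not isolated)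
Conditions: Mg, THF, 23 °C; then 6 (0.45 equiv), THF, −78 °C; aq. NH4Cl
Reagents that add atoms: none
Why: Grignard 1,2-addition: one equivalent deprotonates the naphthol, the magnesium naphthoxide chelates the peri aldehyde, which reacts far faster than the conjugated ester at −78 °C; the new carbinol centre is not controlled and is removed in step 11.

**Step 10**
Reactants: 15 naphthol carbinol
Product: 16 allyl 5-[(4R)-4-ethyl-1-hydroxyhex-5-en-1-yl]-6-methoxy-7-methyl-1,4-dioxo-1,4-dihydronaphthalene-2-carboxylate
Conditions: PhI(OAc)2 (2.2 equiv), MeCN/H2O, 0 °C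
Reagents that add atoms: water, O
Why: Hypervalent-iodine oxidation of a 1-naphthol with a free para position, with water adding at that position, should give the para-quinone without touching the secondary alcohol.

**Step 11**
Reactants: 16 quinone carbinol
Product: 17 allyl 5-[(4R)-4-ethylhex-5-enoyl]-6-methoxy-7-methyl-1,4-dioxo-1,4-dihydronaphthalene-2-carboxylate
Conditions: Dess–Martin periodinane, CH2Cl2, 23 °C
Reagents that add atoms: none
Why: Neutral oxidation of the benzylic alcohol gives the aryl ketone and merges the carbinol epimers, and the electrophilic quinone ester meets no nucleophile.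

**Step 12**
Reactants: 18 allyl alcohol
Product: 19 3-(methoxymethoxy)prop-1-ene
Conditions: MeOCH2Cl, i-Pr2NEt, CH2Cl2, 0 °C
Reagents that add atoms: chloromethyl methyl ether, COCCl
Why: Standard O-alkylation forms the MOM ether.

**Step 13**
Reactants: 19 allyl MOM ether; 20 3-methylbutanal
Product: 22 (3S,4S)-3-(methoxymethoxy)-6-methylhept-1-en-4-ol, via alkoxyallylborane 21 (not isolated)
Conditions: 19, s-BuLi, THF, −78 °C; (+)-Ipc2BOMe; BF3·OEt2; 20, −78 °C; NaOH, H2O2, 0 °C
Reagents that add atoms: none
Why: Asymmetric alkoxyallylboration: the Z-γ-alkoxyallylborane reacts through a closed chair transition state to give the syn relationship, and the isopinocampheyl groups derived from (−)-α-pinene select the aldehyde face, so both centres (3S,4S) should be set at once.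

**Step 14**
Reactants: 22 mono-protected syn diol; 23 ethyl 2-methyl-3-oxobutanoate
Product: 24 (3S,4S)-3-(methoxymethoxy)-6-methylhept-1-en-4-yl 2-methyl-3-oxobutanoate (epimers at the enolisable carbon)
Conditions: DMAP (0.3 equiv), PhMe, 110 °C, 4 Å MS
Reagents that add atoms: none
Why: DMAP-catalysed transesterification of a β-keto ester is driven by removal of ethanol and makes the hindered ester bond before the quaternary carbon exists.

**Step 15**
Reactants: 17 quinone ester; 24 β-keto ester
Product: 26 allyl 5-[(4R)-4-ethylhex-5-enoyl]-1,4,6-trimethoxy-7-methyl-3-[(2S)-1-{[(3S,4S)-3-(methoxymethoxy)-6-methylhept-1-en-4-yl]oxy}-2-methyl-1,3-dioxobutan-2-yl]naphthalene-2-carboxylate, via hydroquinone 25 (not isolated)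
Conditions: 9-O-benzylcupreidine (10 mol %), CH2Cl2, −20 °C; aq. Na2S2O4 wash; then MeI, Cs2CO3, DMF, 23 °C
Reagents that add atoms: iodomethane, CI
Why: Organocatalytic Michael addition (α-arylation of a β-keto ester by a quinone): the enolate attacks the only quinone CH, which is doubly activated by the ester and the ring carbonyl; the bifunctional catalyst selects the enolate face and so sets the quaternary centre, and the hydroquinone is methylated at once so that its hindered OH cannot lactonise onto the side-chain ester.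

**Step 16**
Reactants: 26 allyl ester
Product: 27 5-[(4R)-4-ethylhex-5-enoyl]-1,4,6-trimethoxy-7-methyl-3-[(2S)-1-{[(3S,4S)-3-(methoxymethoxy)-6-methylhept-1-en-4-yl]oxy}-2-methyl-1,3-dioxobutan-2-yl]naphthalene-2-carboxylic acid
Conditions: Pd(PPh3)4 (5 mol %), morpholine, THF, 23 °C
Reagents that add atoms: none
Why: Palladium π-allyl transfer to morpholine frees the di-ortho-substituted acid under neutral conditions that no hydrolysis could match, and the MOM ether, ketones and terminal alkenes are inert.

**Step 17**
Reactants: 27 aryl carboxylic acid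
Product: 30 (3S,4S)-3-(methoxymethoxy)-6-methylhept-1-en-4-yl (5S)-7-[(4R)-4-ethylhex-5-enoyl]-6,8,11-trimethoxy-5,9-dimethyl-2,4-dioxo-2,3,4,5-tetrahydro-1H-naphtho[2,3-b]azepine-5-carboxylate, via acyl azide 28 (not isolated), via aryl isocyanate 29 (not isolated)
Conditions: (PhO)2P(O)N3, Et3N, PhMe, 0 → 85 °C; then MgBr2·OEt2, i-Pr2NEt, CH2Cl2, 23 °C
Reagents that add atoms: diphenylphosphoryl azide, [N-]=[N+]=NP(=O)(Oc1ccccc1)Oc1ccccc1
Why: Proposed new method: the acid is converted into acyl azide 28, which on heating loses N2 with a concerted 1,2-shift of the ring-A carbon from the carbonyl carbon to nitrogen (Curtius rearrangement, forming the N–aryl bond) to give isocyanate 29; MgBr2/i-Pr2NEt then enolises the acetyl group, which has α-hydrogens only on CH3 because its other α-carbon is quaternary, and the magnesium enolate carbon adds to the isocyanate carbon (forming the CH2–C(=O) bond). The closest known reactions are the Curtius rearrangement with intramolecular capture of the isocyanate by a carbon nucleophile (Friedel–Crafts-type lactam closures) and the C-carbamoylation of ketone enolates by isocyanates under soft enolisation; their tandem use to close a seven-membered ring has not been shown. Ring C closes in a 7-endo-dig sense with respect to the N=C bond of the cumulene (7-exo with respect to C=O), the two reacting groups being held ortho on ring A. No stereocentre is formed, and the quaternary centre has no α-hydrogen, so it cannot epimerise. The step needs C- over O-carbamoylation and intra- over intermolecular capture: the chelated magnesium enolate favours C-attack, and the enolate of the aryl ketone on ring B cannot reach the isocyanate because that would demand a strained nine-membered ring across the naphthalene. Formation of the acidic β-keto lactam as its magnesium salt should pull the closure forward.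

**Step 18**
Reactants: 30 β-keto lactam
Product: 31 (3S,4S)-3-(methoxymethoxy)-6-methylhept-1-en-4-yl (5S)-7-[(4R)-4-ethylhex-5-enoyl]-6,8,11-trimethoxy-5,9-dimethyl-2-oxo-4-{[(trifluoromethyl)sulfonyl]oxy}-2,5-dihydro-1H-naphtho[2,3-b]azepine-5-carboxylate
Conditions: NaH (1.05 equiv), PhNTf2, THF, 0 °C
Reagents that add atoms: N-phenylbis(trifluoromethanesulfonimide), O=S(=O)(N(c1ccccc1)S(=O)(=O)C(F)(F)F)C(F)(F)F
Why: One equivalent of base removes only the 1,3-dicarbonyl proton, and O-triflation at the ketone oxygen gives the enol triflate without touching the less acidic aryl ketone.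

**Step 19**
Reactants: 31 enol triflate
Product: 32 (3S,4S)-3-(methoxymethoxy)-6-methylhept-1-en-4-yl (5R)-7-[(4R)-4-ethylhex-5-enoyl]-6,8,11-trimethoxy-5,9-dimethyl-2-oxo-2,5-dihydro-1H-naphtho[2,3-b]azepine-5-carboxylate
Conditions: Pd(OAc)2 (5 mol %), PPh3, HCO2H, Et3N, DMF, 60 °C
Reagents that add atoms: none
Why: Palladium-catalysed formate reduction of the vinyl triflate (oxidative addition, decarboxylation to a palladium hydride, reductive elimination) gives the cis enamide C=C and avoids a hydride reduction that would not distinguish the two ketones.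

**Step 20**
Reactants: 32 diene
Product: 33 Z-configured 15-membered ansa macrolactone (MOM ether; tri-O-methyl naphtho[2,3-b]azepin-2-one form of the target)
Conditions: Ru(NO3)(C,C-chelating 1-adamantyl-3-(2,6-diisopropylphenyl)imidazolin-2-ylidene)(=CH-C6H4-2-OiPr) (7.5 mol %), THF, 40 °C, 1 mM, static vacuum
Reagents that add atoms: none
Why: Ring-closing metathesis joins the two terminal vinyl groups (the conjugated cis enamide is inert); the cyclometalated catalyst forces both ruthenacyclobutane substituents to the face away from the N-aryl group and so should give the Z-alkene kinetically, and high dilution favours the 15-membered ring.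

**Step 21**
Reactants: 33 macrocycle
Product: 34 quinone macrolactone (MOM ether and ring-B methyl ether of the target)
Conditions: (NH4)2Ce(NO3)6 (2.5 equiv), MeCN/H2O, 0 °C
Reagents that add atoms: water, O
Why: Oxidative demethylation occurs on ring A, the most electron-rich ring (two OMe para to each other and the amide nitrogen), and leaves the ring-B ether, the Z-alkene and the MOM ether alone.

**Step 22**
Reactants: 34 protected quinone
Product: 35 CNP0579633.1 (target)
Conditions: BCl3 (4 equiv), CH2Cl2, −78 → −30 °C; pH 7 buffer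
Reagents that add atoms: none
Why: Boron chelation to the aryl ketone directs cleavage of the ortho methyl ether, the MOM acetal is cleaved through its oxocarbenium ion without ionising the allylic carbon, and the neutral work-up avoids acyl migration to the new hydroxyl.

**Compound list**
1 | 4-methoxy-3-methylbenzaldehyde | COc1ccc(C=O)cc1C | starting material
2 | diallyl succinate | C=CCOC(=O)CCC(=O)OCC=C | starting material
3 | (3E)-3-[(allyloxy)carbonyl]-4-(4-methoxy-3-methylphenyl)but-3-enoic acid | OC(=O)C/C(C(=O)OCC=C)=C\c1ccc(OC)c(C)c1 | intermediate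
4 | allyl 4-acetoxy-6-methoxy-7-methylnaphthalene-2-carboxylate | C=CCOC(=O)c1cc(OC(C)=O)c2cc(OC)c(C)cc2c1 | intermediate
5 | allyl 4-acetoxy-5-formyl-6-methoxy-7-methylnaphthalene-2-carboxylate | C=CCOC(=O)c1cc(OC(C)=O)c2c(C=O)c(OC)c(C)cc2c1 | intermediate
6 | allyl 5-formyl-4-hydroxy-6-methoxy-7-methylnaphthalene-2-carboxylate | C=CCOC(=O)c1cc(O)c2c(C=O)c(OC)c(C)cc2c1 | intermediate
7 | (4S)-4-benzyl-1,3-oxazolidin-2-one | O=C1N[C@@H](Cc2ccccc2)CO1 | starting material
8 | (2E)-pent-2-enoic acid | CC/C=C/C(=O)O | starting material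
9 | (2E)-pent-2-enoic pivalic anhydride | CC/C=C/C(=O)OC(=O)C(C)(C)C | intermediate (not isolated)
10 | (4S)-4-benzyl-3-[(2E)-pent-2-enoyl]-1,3-oxazolidin-2-one | CC/C=C/C(=O)N1[C@@H](Cc2ccccc2)COC1=O | intermediate
11 | (4S)-4-benzyl-3-[(3R)-3-ethylpent-4-enoyl]-1,3-oxazolidin-2-one | O=C(C[C@@H](CC)C=C)N1[C@@H](Cc2ccccc2)COC1=O | intermediate
12 | (3R)-3-ethylpent-4-en-1-ol | OCC[C@@H](CC)C=C | intermediate
13 | (3R)-5-bromo-3-ethylpent-1-ene | BrCC[C@@H](CC)C=C | intermediate
14 | [(3R)-3-ethylpent-4-en-1-yl]magnesium bromide | Br[Mg]CC[C@@H](CC)C=C | intermediate (not isolated)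
15 | allyl 5-[(4R)-4-ethyl-1-hydroxyhex-5-en-1-yl]-4-hydroxy-6-methoxy-7-methylnaphthalene-2-carboxylate (both carbinol epimers) | C=CCOC(=O)c1cc(O)c2c(C(O)CC[C@@H](CC)C=C)c(OC)c(C)cc2c1 | intermediate
16 | allyl 5-[(4R)-4-ethyl-1-hydroxyhex-5-en-1-yl]-6-methoxy-7-methyl-1,4-dioxo-1,4-dihydronaphthalene-2-carboxylate | C=CCOC(=O)C1=CC(=O)c2c(C(O)CC[C@@H](CC)C=C)c(OC)c(C)cc2C1=O | intermediate
17 | allyl 5-[(4R)-4-ethylhex-5-enoyl]-6-methoxy-7-methyl-1,4-dioxo-1,4-dihydronaphthalene-2-carboxylate | C=CCOC(=O)C1=CC(=O)c2c(C(=O)CC[C@@H](CC)C=C)c(OC)c(C)cc2C1=O | intermediate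
18 | prop-2-en-1-ol (allyl alcohol) | C=CCO | starting material
19 | 3-(methoxymethoxy)prop-1-ene | C=CCOCOC | intermediate
20 | 3-methylbutanal | CC(C)CC=O | starting material
21 | B-[(Z)-3-(methoxymethoxy)allyl]diisopinocampheylborane (isopinocampheyl groups from (−)-α-pinene) | COCO/C=C\CB([C@H]1C[C@H]2C[C@@H]([C@@H]1C)C2(C)C)[C@H]1C[C@H]2C[C@@H]([C@@H]1C)C2(C)C | intermediate (not isolated)
22 | (3S,4S)-3-(methoxymethoxy)-6-methylhept-1-en-4-ol | C=C[C@H](OCOC)[C@H](CC(C)C)O | intermediate
23 | ethyl 2-methyl-3-oxobutanoate | CCOC(=O)C(C)C(C)=O | starting material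
24 | (3S,4S)-3-(methoxymethoxy)-6-methylhept-1-en-4-yl 2-methyl-3-oxobutanoate | C=C[C@H](OCOC)[C@H](CC(C)C)OC(=O)C(C)C(C)=O | intermediate
25 | allyl 5-[(4R)-4-ethylhex-5-enoyl]-1,4-dihydroxy-6-methoxy-7-methyl-3-[(2S)-1-{[(3S,4S)-3-(methoxymethoxy)-6-methylhept-1-en-4-yl]oxy}-2-methyl-1,3-dioxobutan-2-yl]naphthalene-2-carboxylate | C=C[C@H](OCOC)[C@H](CC(C)C)OC(=O)[C@](C)(C(C)=O)c1c(O)c2c(C(=O)CC[C@@H](CC)C=C)c(OC)c(C)cc2c(O)c1C(=O)OCC=C | intermediate (not isolated)
26 | allyl 5-[(4R)-4-ethylhex-5-enoyl]-1,4,6-trimethoxy-7-methyl-3-[(2S)-1-{[(3S,4S)-3-(methoxymethoxy)-6-methylhept-1-en-4-yl]oxy}-2-methyl-1,3-dioxobutan-2-yl]naphthalene-2-carboxylate | C=C[C@H](OCOC)[C@H](CC(C)C)OC(=O)[C@](C)(C(C)=O)c1c(OC)c2c(C(=O)CC[C@@H](CC)C=C)c(OC)c(C)cc2c(OC)c1C(=O)OCC=C | intermediate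
27 | the corresponding naphthalene-2-carboxylic acid of 26 | C=C[C@H](OCOC)[C@H](CC(C)C)OC(=O)[C@](C)(C(C)=O)c1c(OC)c2c(C(=O)CC[C@@H](CC)C=C)c(OC)c(C)cc2c(OC)c1C(=O)O | intermediate
28 | the corresponding naphthalene-2-carbonyl azide | C=C[C@H](OCOC)[C@H](CC(C)C)OC(=O)[C@](C)(C(C)=O)c1c(OC)c2c(C(=O)CC[C@@H](CC)C=C)c(OC)c(C)cc2c(OC)c1C(=O)N=[N+]=[N-] | intermediate (not isolated)
29 | (3S,4S)-3-(methoxymethoxy)-6-methylhept-1-en-4-yl (2S)-2-{8-[(4R)-4-ethylhex-5-enoyl]-3-isocyanato-1,4,7-trimethoxy-6-methylnaphthalen-2-yl}-2-methyl-3-oxobutanoate | C=C[C@H](OCOC)[C@H](CC(C)C)OC(=O)[C@](C)(C(C)=O)c1c(OC)c2c(C(=O)CC[C@@H](CC)C=C)c(OC)c(C)cc2c(OC)c1N=C=O | intermediate (not isolated)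
30 | (3S,4S)-3-(methoxymethoxy)-6-methylhept-1-en-4-yl (5S)-7-[(4R)-4-ethylhex-5-enoyl]-6,8,11-trimethoxy-5,9-dimethyl-2,4-dioxo-2,3,4,5-tetrahydro-1H-naphtho[2,3-b]azepine-5-carboxylate | C=C[C@H](OCOC)[C@H](CC(C)C)OC(=O)[C@]1(C)C(=O)CC(=O)Nc2c1c(OC)c1c(cc(C)c(OC)c1C(=O)CC[C@@H](CC)C=C)c2OC | intermediate
31 | (3S,4S)-3-(methoxymethoxy)-6-methylhept-1-en-4-yl (5S)-7-[(4R)-4-ethylhex-5-enoyl]-6,8,11-trimethoxy-5,9-dimethyl-2-oxo-4-{[(trifluoromethyl)sulfonyl]oxy}-2,5-dihydro-1H-naphtho[2,3-b]azepine-5-carboxylate | C=C[C@H](OCOC)[C@H](CC(C)C)OC(=O)[C@]1(C)C(OS(=O)(=O)C(F)(F)F)=CC(=O)Nc2c1c(OC)c1c(cc(C)c(OC)c1C(=O)CC[C@@H](CC)C=C)c2OC | intermediate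
32 | (3S,4S)-3-(methoxymethoxy)-6-methylhept-1-en-4-yl (5R)-7-[(4R)-4-ethylhex-5-enoyl]-6,8,11-trimethoxy-5,9-dimethyl-2-oxo-2,5-dihydro-1H-naphtho[2,3-b]azepine-5-carboxylate | C=C[C@H](OCOC)[C@H](CC(C)C)OC(=O)[C@]1(C)C=CC(=O)Nc2c1c(OC)c1c(cc(C)c(OC)c1C(=O)CC[C@@H](CC)C=C)c2OC | intermediate
33 | Z-configured 15-membered ansa macrolactone; allylic OMOM; 6,8,11-trimethoxy naphtho[2,3-b]azepin-2-one; stereocentres as in the target | CC[C@H]1/C=C\[C@H](OCOC)[C@H](CC(C)C)OC(=O)[C@]2(C)C=CC(=O)Nc3c2c(OC)c2c(cc(C)c(OC)c2C(=O)CC1)c3OC | intermediate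
34 | quinone form of 33: the target with its allylic OH as MOM ether and its phenol as methyl ether | CC[C@H]1/C=C\[C@H](OCOC)[C@H](CC(C)C)OC(=O)[C@]2(C)C=CC(=O)NC3=C2C(=O)c2c(cc(C)c(OC)c2C(=O)CC1)C3=O | intermediate
35 | CNP0579633.1 | CC[C@H]1/C=C\[C@H](O)[C@H](CC(C)C)OC(=O)[C@]2(C)C=CC(=O)NC3=C2C(=O)c2c(cc(C)c(O)c2C(=O)CC1)C3=O | target

**Count**
Total: 22 steps. Longest linear sequence: 15 steps (steps 1–4, 9–11 and 15–22, from 1).

**Steps most likely to fail**

1. Step 17. The isocyanate may be lost before enough enolate is present: traces of water would hydrolyse it to the aniline, which should condense with the neighbouring acetyl group to an indolenine, and the isocyanate may oligomerise. The fallback sets out from acid 27 and comes back at 30, using known chemistry. The Curtius rearrangement of 27 ((PhO)2P(O)N3, Et3N, PhMe, 85 °C) is run in the presence of imidazole, which traps isocyanate 29 as the storable N-aryl imidazole-1-carboxamide F1. After isolation, F1 is treated with KH (2.2 equiv) in THF at 0 °C. The N-anion expels imidazolide and regenerates the isocyanate next to the preformed potassium enolate of the acetyl group, which closes to 30. Carbamoylimidazoles as isocyanate equivalents and the C-carbamoylation of ketone enolates are both established.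

2. Step 15. Facial discrimination may be poor because the acyclic enolate is geometrically mobile, and the hydroquinone may lactonise onto the side-chain ester before it is methylated. The fallback sets out from 24 and 17 and comes back at 26. Keto ester 24 is condensed with valine diethylamide (enantiomer chosen for the (S) quaternary centre of 25; cat. HCl, 4 Å MS, PhMe) to the enamino ester F2. Addition of F2 to quinone 17 with Cu(OAc)2·H2O (5 mol %) in acetone, then aqueous HCl, should give hydroquinone 25 under auxiliary control. It is methylated as in step 15 to give 26.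

3. Step 20. Turnover may be slow at the two allylically branched vinyl groups, and secondary metathesis may erode the Z-selectivity. The fallback sets out from 32 and comes back at 33. Both vinyl groups of 32 are first capped by cross-metathesis with (Z)-but-2-ene, using Ru(3,6-dichlorobenzene-1,2-dithiolate)(SIMes)(=CH-C6H4-2-OiPr), to give the bis-(Z)-propenyl compound F3. Stereoretentive ring-closing metathesis of F3 with the same dithiolate catalyst at high dilution should then pass the Z geometry on to macrocycle 33.

**Further compounds**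
F1 | step 17 | (3S,4S)-3-(methoxymethoxy)-6-methylhept-1-en-4-yl (2S)-2-{8-[(4R)-4-ethylhex-5-enoyl]-3-[(1H-imidazol-1-ylcarbonyl)amino]-1,4,7-trimethoxy-6-methylnaphthalen-2-yl}-2-methyl-3-oxobutanoate | C=C[C@H](OCOC)[C@H](CC(C)C)OC(=O)[C@](C)(C(C)=O)c1c(OC)c2c(C(=O)CC[C@@H](CC)C=C)c(OC)c(C)cc2c(OC)c1NC(=O)n1ccnc1
F2 | step 15 | (3S,4S)-3-(methoxymethoxy)-6-methylhept-1-en-4-yl (2Z)-3-{[1-(diethylamino)-3-methyl-1-oxobutan-2-yl]amino}-2-methylbut-2-enoate (valine auxiliary drawn without its configuration) | C=C[C@H](OCOC)[C@H](CC(C)C)OC(=O)/C(C)=C(C)\NC(C(C)C)C(=O)N(CC)CC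
F3 | step 20 | bis-(Z)-propenyl analogue of 32 (both terminal CH=CH2 groups replaced by (Z)-CH=CH-CH3) | C/C=C\[C@H](OCOC)[C@H](CC(C)C)OC(=O)[C@]1(C)C=CC(=O)Nc2c1c(OC)c1c(cc(C)c(OC)c1C(=O)CC[C@@H](CC)/C=C\C)c2OC
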